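substrate 0.054 M; reagent in the second phase 0.216 M; time 15 h; volume of the second phase over the first 1.0

    reagent in the reaction phase + target → over-reaction product (k1 = 6.6 M⁻¹ h⁻¹)
    reagent in the reaction phase ⇌ reagent in the second phase, rate k2*([reagent in the reaction phase] - [reagent in the second phase]/K2) per volume of the first phase (K2 = 0.33, k2 = 0.20 h⁻¹)
    substrate + target → side product (k3 = 0.78 M⁻¹ h⁻¹)
    substrate + reagent in the reaction phase → target (k4 = 26 M⁻¹ h⁻¹)
    target → decomposed product (k5 = 0.081 h⁻¹)
    target ⇌ product in the second phase, rate k6*([target] - [product in the second phase]/K6) per volume of the first phase (K6 = 9.6, k6 = 0.19 h⁻¹)

- amount of target and product in the second phase together at 15 h, in percent of the substrate charged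
- the change that raises the amount of target and product in the second phase together at 15 h, in percent of the substrate charged most ("none" if none brings more than 2 percentage points) (violet / ochre / grey / none)
- amount of target and product in the second phase together at 15 h, in percent of the substrate charged, after grey

- a species is counted by the substrate in it: one side product counts as two
- amounts and yields of target count product in the second phase too
- in the second phase: reagent in the second phase, product in the second phase; everything else is in the first
- charges count per volume of the first phase; a concentration in a rate is the amount of a species over the volume of its own phase; every rate counts per litre of the first phase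
- run time (flask): 15 h

**The leftover.** I start from what stays over. Each substrate costs one reagent to become target and one more if that target over-reacts, so a charge wholly over-reacted leaves 0.108 M of reagent. Shared between the phases at partition ratio 0.33, this puts R* = 0.0812 M in the reaction phase, and I freeze it there.

**Fast rungs.** Reagent relaxes between the phases in 1.24 h. Reagent in the reaction phase, meeting the substrate as charged, has a shorter half-life by that step alone, 0.49 h. I count the substrate as target, since its constant towards target is 33.3 times that towards side product. With R* frozen, target has a pseudo-first-order loss L = 0.617 h⁻¹, from decomposition and over-reaction. It lives 1.24 h in the reaction phase, about as long as reagent takes to relax, so the freeze is rough.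

**Middle rung.** A target either crosses or is lost. The capture share φ, the transfer coefficient over itself plus L, is 23.5%.

**Slow rung.** Captured product leaks back at 0.0198 h⁻¹, and the share 1 − φ of each leak is lost, so the pair fades at λ = 0.0151 h⁻¹. That is a time of 66.2 h, longer than the run. My reckoning is φ·exp(−λt) = 18.8%.

Violet, doubling the transfer coefficient of target, lifts φ to 38.1% and gives 26.4%. Grey drops φ to 10.1% and gives 7.74%. Ochre does not enter φ as I reckon it, so I put no number on it. I commit to violet.

**The forecast.** The forecast says 21% (18% to 24%), violet, and 13% after grey (10.5% to 15.5%), holding that “Violet nearly doubles capture”.

**The result.** The flask gives 21.1% against my 18.8%, and 12.6% after grey against my 7.74%. Its reagent in the reaction phase reads 0.0955 M at 15.0 h, against my R* of 0.0812 M. The best change is violet, gaining 8.6 percentage points, while ochre loses 2.8 points. My violet ratio, 1.40, applied to the flask's figure gives a gain of 8.5 points.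

**Second flask.** With 0.013 M of substrate, the same reckoning gives R* = 0.143 M, φ = 15.7% and a yield of 12.2%. That flask gives 16.7%, with its reagent in the reaction phase at 0.145 M at 15.0 h.

The constants used here are assumed; the result is computed.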